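## Retrosynthetic overview
1. The C3 carbinol is installed last, by α′-hydroxylation of the fully assembled keto-ester under substrate control from the angular methyl.
2. The key disconnection is the C6–O ester bond. It is made directly from an unfunctionalised C6–H of the bicyclic dienone and the free (6R)-dienoic acid by palladium-catalysed ε-C–H acyloxylation, with no C6 alcohol and no protecting groups.
3. The dienone comes from γ,δ-dehydrogenation of the cis-4a,5-dimethyloctalone, which comes from a Michael/aldol annulation.
4. Ring order: ring A (later the ester-bearing ring) is bought as 2-methylcyclohexenone and receives the C5 methyl by catalytic asymmetric conjugate addition. Ring B (the enone ring) is closed second with methyl vinyl ketone, which fixes C4a.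
5. The acid comes from carbenoid ring opening of 2-ethylfuran with ethyl diazoacetate, then catalytic asymmetric methyl addition to the ketone (sets C6′), then saponification.

**Locants.** The bicycle keeps the naphthalen-2(3H)-one locants of 6 and 7 throughout: C2 is the ketone, C3 the α′-carbon, C4a the quaternary carbon, C5 the CHMe carbon and C6 the ε-carbon. Primed locants refer to the acid chain. The β face is the face carrying both ring methyl groups.

**Assumption.** The facial sense of the two catalytic asymmetric additions (steps 1 and 5) is assigned by analogy with the parent substrates of each catalyst. If either is reversed, the enantiomeric ligand is used.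

## Route

Step 1
Reactants: 1 2-methylcyclohex-2-en-1-one
Product: 3 {[(3S)-2,3-dimethylcyclohex-1-en-1-yl]oxy}trimethylsilane, via dimethylaluminium enolate 2 (not isolated)
Conditions: AlMe3 (1.3 equiv), Cu(O2CC4H3S) (copper thiophene-2-carboxylate, 2 mol %), (S,R,R)-BINOL-derived N,N-bis(1-phenylethyl)phosphoramidite (4 mol %), Et2O, −30 °C; then TMSOTf (1.5 equiv), THF, −30 to 0 °C; cold aq NaHCO3
Reagents that add atoms: trimethylaluminium, C[Al](C)C; trimethylsilyl trifluoromethanesulfonate, C[Si](C)(C)OS(=O)(=O)C(F)(F)F
Why: Copper-catalysed asymmetric conjugate addition, in which the chiral monovalent copper–phosphoramidite complex transfers methyl to one face of C3 (sets 3S, the future C5) and O-silylation of the regiodefined aluminium enolate locks the tetrasubstituted enol ether.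

Step 2
Reactants: 3 {[(3S)-2,3-dimethylcyclohex-1-en-1-yl]oxy}trimethylsilane; 4 methyl vinyl ketone
Product: 6 (4aR,5S)-4a,5-dimethyl-4,4a,5,6,7,8-hexahydronaphthalen-2(3H)-one, via 1,5-diketone 5 (not isolated)
Conditions: 4 (1.3 equiv), BF3·OEt2 (0.3 equiv), iPrOH (1.1 equiv), CH2Cl2, −78 °C; crude, then KOH (0.5 equiv), EtOH, 60 °C
Reagents that add atoms: none
Why: Mukaiyama–Michael addition followed by aldol condensation (Robinson annulation), in which the C3 methyl of 3 sits pseudo-axial to avoid allylic strain with the vinylic methyl, so 4 adds to the opposite face and the two methyl groups end up cis (sets 4aR).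

Step 3
Reactants: 6 (4aR,5S)-4a,5-dimethyl-4,4a,5,6,7,8-hexahydronaphthalen-2(3H)-one
Product: 7 (4aR,5S)-4a,5-dimethyl-4,4a,5,6-tetrahydronaphthalen-2(3H)-one
Conditions: chloranil (1.3 equiv), t-BuOH, reflux
Reagents that add atoms: none
Why: Quinone dehydrogenation through the extended (thermodynamic) dienol, in which hydride abstraction from C7 gives the linear C1=C8a–C8=C7 dienone, as in the 4-en-3-one to 4,6-dien-3-one conversion of steroids, and no stereocentre is touched.

Step 4
Reactants: 8 2-ethylfuran; 9 ethyl diazoacetate
Product: 11 ethyl (2E,4E)-6-oxoocta-2,4-dienoate, via (2E,4Z)-isomer 10 (not isolated)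
Conditions: 8 (3 equiv), Rh2(OAc)4 (0.5 mol %), CH2Cl2, rt, slow addition of 9; then I2 (5 mol %), rt
Reagents that add atoms: none
Why: Rhodium-carbenoid attack on the unsubstituted C4=C5 bond of the furan and spontaneous ring opening (furan unravelling) give the Z,E keto-dienoate, which iodine-catalysed isomerisation converts into the thermodynamic E,E isomer.

Step 5
Reactants: 11 ethyl (2E,4E)-6-oxoocta-2,4-dienoate
Product: 12 ethyl (2E,4E,6R)-6-hydroxy-6-methylocta-2,4-dienoate
Conditions: ZnMe2 (3 equiv), Ti(OiPr)4 (1.2 equiv), bis(2-exo-hydroxycamphor-10-sulfonamide) of (1R,2R)-cyclohexane-1,2-diamine (10 mol %), toluene, rt, 48 h; water, Celite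
Reagents that add atoms: dimethylzinc, C[Zn]C
Why: Titanium-catalysed asymmetric 1,2-addition of a dialkylzinc to a ketone, in which the chiral titanium bis(sulfonamide) complex tells the flat dienyl arm from the ethyl arm and passes methyl (as MeTi(OiPr)3) to the Si face of the ketone (sets 6R), while the ester and diene survive because methyltitanium species are strictly 1,2- and ketone-selective.

Step 6
Reactants: 12 ethyl (2E,4E,6R)-6-hydroxy-6-methylocta-2,4-dienoate
Product: 13 (2E,4E,6R)-6-hydroxy-6-methylocta-2,4-dienoic acid
Conditions: LiOH (3 equiv), THF/H2O 3:1, rt; 1 M HCl to pH 4, 0 °C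
Reagents that add atoms: lithium hydroxide, [Li+].[OH-]
Why: Plain saponification, in which the carbinol carbon bears no hydrogen and cannot epimerise, and the E,E geometry rules out lactonisation.

Step 7
Reactants: 7 (4aR,5S)-4a,5-dimethyl-4,4a,5,6-tetrahydronaphthalen-2(3H)-one; 13 (2E,4E,6R)-6-hydroxy-6-methylocta-2,4-dienoic acid
Product: 14 (1R,2S,8aR)-1,8a-dimethyl-6-oxo-1,2,6,7,8,8a-hexahydronaphthalen-2-yl (2E,4E,6R)-6-hydroxy-6-methylocta-2,4-dienoate
Conditions: 7 (1.5 equiv), 13 (1.0 equiv), Pd(O2CCF3)2 (10 mol %), 4,5-diazafluoren-9-one (12 mol %), 2,6-dimethyl-1,4-benzoquinone (1.5 equiv), iPr2NEt (0.5 equiv), 4 Å MS, 1,4-dioxane, 45 °C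
Reagents that add atoms: none
Why: Proposed new method: bis-vinylogous (ε-selective) dehydrogenative allylic C–H acyloxylation of a linear dienone with a complex acid as limiting reagent; the electrophilic divalent palladium complex binds C7=C8 of 7 on the open α face (anti to both methyl groups) while external carboxylate/amine removes the ketone-acidified, stereoelectronically aligned pseudo-axial 6β-H, giving a cationic η3-allyl (C6–C8) whose two free sites are filled by the chelating diazafluorenone, so inner-sphere delivery and β-hydride loss are suppressed and the carboxylate of 13 must attack from outside, anti to the metal, on the β face and at C6 (the terminus remote from the electron-poor enone and the only one that restores the conjugated dienone), which forms the C6–O bond and sets 6S; the quinone returns zerovalent palladium to the divalent state and the amine buffers the released CF3CO2H to protect the tertiary alcohol; the closest known reactions are the palladium/sulfoxide allylic C–H esterification of terminal alkenes and the quinone-driven anti acyloxylation of cyclic η3-allylpalladium intermediates in diene 1,4-diacyloxylation.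

Step 8
Reactants: 14 (1R,2S,8aR)-1,8a-dimethyl-6-oxo-1,2,6,7,8,8a-hexahydronaphthalen-2-yl (2E,4E,6R)-6-hydroxy-6-methylocta-2,4-dienoate
Product: 16 (1R,2S,7R,8aR)-7-hydroxy-1,8a-dimethyl-6-oxo-1,2,6,7,8,8a-hexahydronaphthalen-2-yl (2E,4E,6R)-6-hydroxy-6-methylocta-2,4-dienoate, via disodium enolate alkoxide 15 (not isolated)
Conditions: NaN(SiMe3)2 (2.2 equiv), THF, −78 °C; 2-(benzenesulfonyl)-3-phenyloxaziridine (1.3 equiv), −78 °C; AcOH quench
Reagents that add atoms: 2-(benzenesulfonyl)-3-phenyloxaziridine, O=S(=O)(c1ccccc1)N1OC1c1ccccc1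
Why: Davis enolate hydroxylation, in which the first equivalent of base parks the tertiary alcohol as its alkoxide, the second removes the kinetically accessible α′-H at C3 to give the cross-conjugated enolate (the dienoate has no enolisable hydrogen), and the oxaziridine approaches the α face, anti to the axial C4a methyl, giving the equatorial 3R carbinol, which is also the thermodynamic epimer.

## Compound list
1 | 2-methylcyclohex-2-en-1-one | CC1=CCCCC1=O | starting material
2 | dimethylaluminium (3S)-2,3-dimethylcyclohex-1-en-1-olate | C1CCC(O[Al](C)C)=C(C)[C@H]1C | intermediate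
3 | {[(3S)-2,3-dimethylcyclohex-1-en-1-yl]oxy}trimethylsilane | C1CCC(O[Si](C)(C)C)=C(C)[C@H]1C | intermediate
4 | methyl vinyl ketone (but-3-en-2-one) | C=CC(C)=O | starting material
5 | (2R,3S)-2,3-dimethyl-2-(3-oxobutyl)cyclohexan-1-one | C1CCC(=O)[C@@](CCC(C)=O)(C)[C@H]1C | intermediate
6 | (4aR,5S)-4a,5-dimethyl-4,4a,5,6,7,8-hexahydronaphthalen-2(3H)-one | C1CCC2=CC(=O)CC[C@]2(C)[C@H]1C | intermediate
7 | (4aR,5S)-4a,5-dimethyl-4,4a,5,6-tetrahydronaphthalen-2(3H)-one | C1C=CC2=CC(=O)CC[C@]2(C)[C@H]1C | intermediate
8 | 2-ethylfuran | CCc1ccco1 | starting material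
9 | ethyl diazoacetate | CCOC(=O)C=[N+]=[N-] | starting material
10 | ethyl (2E,4Z)-6-oxoocta-2,4-dienoate | CCC(=O)/C=C\C=C\C(=O)OCC | intermediate
11 | ethyl (2E,4E)-6-oxoocta-2,4-dienoate | CCC(=O)/C=C/C=C/C(=O)OCC | intermediate
12 | ethyl (2E,4E,6R)-6-hydroxy-6-methylocta-2,4-dienoate | CC[C@@](C)(O)/C=C/C=C/C(=O)OCC | intermediate
13 | (2E,4E,6R)-6-hydroxy-6-methylocta-2,4-dienoic acid | CC[C@@](C)(O)/C=C/C=C/C(=O)O | intermediate
14 | (1R,2S,8aR)-1,8a-dimethyl-6-oxo-1,2,6,7,8,8a-hexahydronaphthalen-2-yl (2E,4E,6R)-6-hydroxy-6-methylocta-2,4-dienoate | CC[C@@](C)(O)/C=C/C=C/C(=O)O[C@H]1C=CC2=CC(=O)CC[C@]2(C)[C@H]1C | intermediate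
15 | disodium salt of 14 (C2–C3 enolate and C6′ alkoxide) | [Na+].[Na+].CC[C@@](C)([O-])/C=C/C=C/C(=O)O[C@H]1C=CC2=CC([O-])=CC[C@]2(C)[C@H]1C | intermediate
16 | (1R,2S,7R,8aR)-7-hydroxy-1,8a-dimethyl-6-oxo-1,2,6,7,8,8a-hexahydronaphthalen-2-yl (2E,4E,6R)-6-hydroxy-6-methylocta-2,4-dienoate (CNP0260852.1) | CC[C@@](C)(O)/C=C/C=C/C(=O)O[C@H]1C=CC2=CC(=O)[C@H](O)C[C@]2(C)[C@H]1C | target

## Step count and weak points
**Total steps:** 8.

**Longest linear sequence:** 5 steps. Both branches have this length: 1 → 3 → 6 → 7 → 14 → 16, and 8 → 11 → 12 → 13 → 14 → 16.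

**Most likely to fail, first: step 7, the proposed C–H acyloxylation.**
- C–H cleavage may not occur on an internal, electron-poor alkene.
- β-Hydride loss from C5 could give the trienone.
- α′,β′-Dehydrogenation of ring B could compete.
- Partial inner-sphere delivery would give the 6α-epimer.

The fallback uses known chemistry only. It sets out from 7 and comes back to the route at 14. Compound 7 is treated with TBSOTf/Et3N (CH2Cl2, 0 °C) to give the fully extended silyl trienol ether F1. This is the same ε-enolisation that turns steroidal 4,6-dien-3-ones into 3,5,7-trienol derivatives. Vinylogous Rubottom oxidation of its terminal C6=C7 bond follows (dimethyldioxirane, acetone/CH2Cl2, −40 °C, then aqueous citric acid). It gives two separable ε-hydroxy dienones, the 6α-alcohol F2 and the 6β-alcohol F3. Both converge on 14. The 6α-alcohol F2 reacts with 13 by Mitsunobu esterification (PPh3, DIAD, toluene, 0 °C) with inversion at C6. The 6β-alcohol F3 reacts with 13 by Steglich acylation (EDC·HCl, DMAP, CH2Cl2) with retention. The tertiary alcohol of 13 is inert under both sets of conditions.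

**Second: step 8, late-stage enolate hydroxylation.**
- ε-Deprotonation at C6 may compete with α′-deprotonation.
- The enolate may add to the sulfonimine by-product.
- The allylic ester may be lost under strong base.

The fallback sets out from 14 and comes back at 16. Base-free α′-acetoxylation with Mn(OAc)3 (benzene, reflux, water separator) goes through the trivalent manganese enolate and gives the 3-acetate F4. Brief methanolysis (K2CO3, MeOH, 0 °C) then removes only the ketone-activated acetate. It also equilibrates C3 to the equatorial 3R carbinol, delivering 16.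

**Third: step 5, asymmetric methyl addition.**
- ZnMe2 is sluggish.
- The dienyl/ethyl discrimination on this acceptor-substituted ketone may give only moderate ee.

The fallback sets out from 11 and comes back at 12. Non-selective 1,2-addition (MeMgBr, CeCl3, THF, −78 °C) gives the racemic hydroxy ester F5. This is resolved by preparative supercritical-fluid chromatography on an amylose tris(3,5-dimethylphenylcarbamate) phase. The (6R)-enantiomer is 12, and the (6S)-hydroxy ester F6 is discarded.

## Further compounds
F1 | step 7 | tert-butyl{[(4aR,5S)-4a,5-dimethyl-3,4,4a,5-tetrahydronaphthalen-2-yl]oxy}dimethylsilane | C1=CC=C2C=C(O[Si](C)(C)C(C)(C)C)CC[C@]2(C)[C@H]1C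
F2 | step 7 | (4aR,5R,6R)-6-hydroxy-4a,5-dimethyl-4,4a,5,6-tetrahydronaphthalen-2(3H)-one | O[C@@H]1C=CC2=CC(=O)CC[C@]2(C)[C@H]1C
F3 | step 7 | (4aR,5R,6S)-6-hydroxy-4a,5-dimethyl-4,4a,5,6-tetrahydronaphthalen-2(3H)-one | O[C@H]1C=CC2=CC(=O)CC[C@]2(C)[C@H]1C
F4 | step 8 | (1R,2S,7R,8aR)-7-acetoxy-1,8a-dimethyl-6-oxo-1,2,6,7,8,8a-hexahydronaphthalen-2-yl (2E,4E,6R)-6-hydroxy-6-methylocta-2,4-dienoate | CC[C@@](C)(O)/C=C/C=C/C(=O)O[C@H]1C=CC2=CC(=O)[C@H](OC(C)=O)C[C@]2(C)[C@H]1C
F5 | step 5 | ethyl (2E,4E)-6-hydroxy-6-methylocta-2,4-dienoate, racemic | CCC(C)(O)/C=C/C=C/C(=O)OCC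
F6 | step 5 | ethyl (2E,4E,6S)-6-hydroxy-6-methylocta-2,4-dienoate | CC[C@](C)(O)/C=C/C=C/C(=O)OCC
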